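Readings and results were computed with made-up constants; scatter was added.

I ask which of these flasks holds the most product at 20 h, which holds the least, and how much each of those two holds.

common to all: substrate 0.020 M; initiator 0.20 mM

|  | partner | temperature | remark | time |
|---|---|---|---|---|
| south-west | 0.0054 M | 85 °C | run made earlier |  |
| east | 0.020 M | 105 °C | run made earlier |  |
| Monday's | 0.00800 M | 90 °C |  | 20 h |
| Saturday's | 0.0300 M | 90 °C |  | 20 h |
| Friday's | 0.0300 M | 120 °C |  | 20 h |
| Tuesday's | 0.00800 M | 120 °C |  | 20 h |

- south-west (time / h: product / %, substrate / %): 1.50: 4.1, 95.8; 4.00: 9.3, 93.4; 8.00: 14.6, 84.7; 20.0: 25.7, 74.6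
- east (time / h: product / %, substrate / %): 0.667: 5.3, 94.6; 2.00: 14.8, 85.2; 4.00: 27.3, 73.3; 10.0: 53.2, 46.4

(scatter of a reading: 0.5 percentage points)

- the earlier runs were read with a standard deviation of 0.5 percentage points

1. all flasks from highest to lowest amount of product, in percent of the substrate charged, at 20 h (Monday's / Saturday's / Friday's / Tuesday's)
2. the amount of product, in percent of the substrate charged of the flask you put first, at 20 h
3. the amount of product, in percent of the substrate charged of the flask you put last, at 20 h

I fold the charges into one number, the cap, which is the smaller of one and partner charged over substrate charged: 100% in Saturday's and Friday's, and 40.0% in Monday's and Tuesday's. In words, it is the share of the substrate that can become product if each product takes one substrate and one partner and partner goes nowhere else, so in Saturday's and Friday's, where partner over substrate is 150%, the substrate charged is what bounds the cap. The south-west run has a cap of 27.0%, and its product reads 25.7% at 20.0 h, so at long times that run looks like a stop at the cap. The east run, with a cap of 100%, shows the other end: its last substrate reading gives a time constant of 13.0 h, shorter than the 20 h asked about. Joining the ends, I let product climb on such a time constant until it meets the cap. So I put Saturday's and Friday's above Monday's and Tuesday's, where partner is the limiting reagent and the cap is lower. But one number is not enough, since it is equal within each pair, and the temperatures, 90 °C against 120 °C, have to split the pairs. I expect Friday's to lead Saturday's, and I leave Monday's against Tuesday's open.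

The forecast gives Friday's > Saturday's > Tuesday's > Monday's, with 88% (76% to 96%) for the first flask and 35% (30% to 38%) for the last, and it says “Tuesday's hits the 40% cap”.

The flasks give Friday's > Saturday's > Monday's > Tuesday's, with 55.4% in Friday's and 27.8% in Tuesday's.

    partner → decomposed reagent (k = 0.0215 /h, Ea = 121 kJ/mol)
    2 second chain carrier → ended chains (k = 1.20 × 10⁸ /M/s, Ea = 11.0 kJ/mol)
    substrate + initiating radical → capped initiator + first chain carrier (k = 1.78 × 10⁵ /M/s, Ea = 17.0 kJ/mol)
    partner + first chain carrier ⇌ product + second chain carrier (K = 0.132, k = 1.90 × 10⁷ /M/h, Ea = 21.0 kJ/mol, ΔH = −5.00 kJ/mol)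
    initiator → 2 initiating radical (k = 0.00608 /h, Ea = 130 kJ/mol)
    substrate + second chain carrier → by-product + first chain carrier (k = 1.74 × 10⁷ /M/h, Ea = 19.0 kJ/mol)
    (constants at 90 °C)

Tuesday's ends with partner at 0% of its charge and product at 69.5% of its cap, and Friday's, with partner at 0%, reaches 55.4% of its cap and holds 0.0189 M of decomposed reagent. The neighbouring flask repeats Friday's with 0.018 M of partner, so its cap is 90.0%. Its partner also ends at 0%, and its product stands at 44.8%, which is 49.8% of that cap.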